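## The problem

Atom labels follow benzofuranone numbering (O1, C2=O, C3=CH2, C3a, C4, C5, C6, C7, C7a; C2′ is the side-chain methine). TBS = tert-butyldimethylsilyl, TBDPS = tert-butyldiphenylsilyl.

The target is a cis-fused α-methylene-γ-butyrolactone on a cyclohexene. The carbocycle carries three contiguous stereocentres, C3a (R), C4 (R) and C7a (R), with all three hydrogens on one face, next to a tetrasubstituted C5=C6 alkene that bears the methyl group and a branched five-carbon chain. Two further centres lie outside the ring, C2′ (S) and the α-carbon of the (R)-2-methylbutanoate; neither can be induced from the ring, so both must be bought. C7a, once fixed absolutely, can direct C3a through the ring fusion, and C3a can direct C4. The methylene lactone is a Michael acceptor and isomerises to the butenolide with base, the allylic C4 ester can ionise or eliminate towards C3a, and its α-centre is epimerisable, so methylene and ester must arrive late and under mild conditions. Any intermediate with a C4 ketone has the C7a oxygen in the β-position and aromatises to a phenol once that oxygen is expelled. The enabling feature is that C3a, which carries C3, sits between the oxygenated carbons C7a and C4. A two-carbon radical hung on the C7a oxygen reaches C3a by 5-exo closure; if C3a=C4 is the enol ether of a C4 ketone conjugated with C5=C6, the adduct radical is allylic and α-oxygenated, and hydrogen capture at C4 sets the third ring stereocentre while the tetrasubstituted alkene stays in place.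

## Retrosynthesis

**Ester and silyl ethers (34 ⇒ 33 ⇒ 30 + 31).** The primary hydroxyl of 34 is masked as the TBDPS ether 33, and the C4–O acyl bond is cut to the allylic alcohol 30 and (R)-2-methylbutanoic acid 31. Acylating last keeps the epimerisable ester away from every enolate step. The forward reaction needs only a carbodiimide coupling that does not touch the methylene lactone.

**Methylene and lactone oxidation level (30 ⇒ 29 ⇒ 25 ⇒ 23).** The C3=CH2 bond is cut back to the saturated lactone 25 (Mannich methylenation of its enolate), with C4 carried as a TBS ether (29). Lactone 25 is the oxidation product of the lactol ethyl ether 23. Bringing C2 in at the acetal level is what allows a radical closure; an ester tether would cyclise poorly. The price is one oxidation, which also erases the acetal stereocentre.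

**Key cut (23 ⇒ 22).** The C3–C3a bond and the C4–H bond are cut together, leading to the bromoacetal 22 of a cross-conjugated silyl dienol ether. Against the neighbouring cuts (lactonisation of a C3a acetic acid, or alkylation of a C4 ketone enolate followed by separate reduction), this one forms the ring-joining C–C bond, fixes the cis fusion through the tether and sets C4 in one operation. 22 has a single ring and only the C7a and C2′ centres. The forward reaction must close 5-exo and must deliver hydrogen to C4, not C6, from the face away from the new bond.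

**Tether and enol ether (22 ⇒ 20 ⇒ 18 + 19).** The O–Si bond is cut to the enone 20 (kinetic α′-enolisation at C3a), and the mixed acetal is cut to the hydroxy enone 18, ethyl vinyl ether 19 and a bromine source. The bromoacetal must precede the enol ether because NBS would brominate the latter. The enolate of 20 must be trapped before it expels the C7a oxygen.

**Carbocycle (18 ⇒ 17 ⇒ 15).** The C5=C6 bond is cut by an aldol condensation to the 1,5-diketone 15, with the C7a oxygen protected as a TBS ether (17). This cut turns the ring into a chain whose only stereocentres are C7a and C2′. It is preferred to a cut at C4–C5 or to a cyclohexanedione route because a symmetric 1,3-dione would destroy the C7a information. The closure must give the tetrasubstituted enone without losing the β-silyloxy group.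

**Chain assembly (15 ⇒ 14 ⇒ 6 + 11; 11 ⇒ 7 + 8).** Both ketones are unmasked from the bis-dithiane 14. The C3a–C4 bond is cut to the lithiated dithiane of 6 and the epoxide 11, and the C6–C7 bond of 11 to 2-methyl-1,3-dithiane 7 and (R)-epichlorohydrin 8. One three-carbon linchpin thus supplies C7, C7a and C3a, and C7a is bought. With the methyl dithiane added first, the (R)-enantiomer of 8 gives the required (R)-C7a.

**Side-chain fragment (6 ⇒ 5 ⇒ 4 ⇒ 2 ⇒ 1).** Dithiane 6 comes from (S)-citronellal 1. C1 and C2 of citronellal become C4 and C5, C3 is C2′, and the isopropylidene end is cut off by ozonolysis (via acetal 2) to leave the primary alcohol 4, protected as 5. The forward sequence only has to keep the two chain ends distinct.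

## Roads not taken

**Alternative 1:** The carbocycle is cut at C3a–C4 by a lactone enolate Claisen rearrangement. The six-membered lactone A1 is enolised and O-silylated (LiN(iPr)2, Me3SiCl) and rearranges on warming through a boat transition state to the cyclohexene carboxylic acid A2.
- Merits: the sigmatropic shift places the C5=C6 alkene without any regiochemical choice and sets C3a and C4 together, with no tin. On alkene placement it is better than the chosen plan, whose radical step must win a competition between two allyl termini.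
- Weak points: A1 needs a quaternary carbinol centre of defined configuration and a geometrically pure (E) silyl enol ether of an α-branched aldehyde, both built only to be destroyed. Its enolisation has the C7a oxygen β to the enolate. In A2 the carboxyl carbon is C3, so C2 must still be added by reduction and homologation before lactonisation and methylenation.
- Comparison: the chosen plan sets against the cleaner alkene placement a tether that delivers C2 and C3 together at the correct oxidation pattern, and a far shorter route from purchasable chirality.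

**Alternative 2:** The carbocycle is cut at C4–C5 and C6–C7. Zerovalent nickel (Ni(cod)2 with a bulky phosphine) would join the lactone-fused cyclobutanone A3 and the chiral alkyne A4 by oxidative cyclisation, β-carbon elimination and reductive elimination, giving the lactone enone A5.
- Merits: it is the most convergent route. Two C–C bonds form in one step, the lactone and both fusion centres are already present in A3, and the side chain arrives intact in A4. If it worked it would be shorter than the chosen route, which spends eleven steps before its key step.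
- Weak points: the branched alkyne terminus must bond to the carbonyl carbon, whereas nickel normally joins the less hindered alkyne carbon there, so the regioisomer with methyl at C5 is expected to dominate. A5 has O1 β to the C4 ketone and can open and aromatise. C4 must still be reduced in a separate stereoselective step.
- Comparison: the chosen plan sets against the convergence an unambiguous placement of every substituent and the setting of C4 in the ring-forming step.

**Alternative 3:** C3a–C7a, C2–C3 and O1–C2 are cut at once. Heating the (Z)-allenyl aldehyde A6 with Mo(CO)6 and dimethyl sulfoxide (hetero-Pauson–Khand reaction) would close the cyclohexene and the methylene lactone together to give A7, which is identical with compound 29 of the chosen route.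
- Merits: both rings, the lactone carbonyl and the methylene arrive in one step, so lactol oxidation and Mannich methylenation are saved. In end-game economy it is better than the chosen plan.
- Weak points: A6 needs a stereodefined tetrasubstituted (Z)-alkene with a β,γ-unsaturated aldehyde that conjugates easily, and a C4 carbinol next to the allene that must control C3a and C7a by 1,2-induction. Six-membered closure in this reaction is less secure than five-membered, and the metal is stoichiometric.
- Comparison: the chosen plan sets against it that every precursor is made by standard reactions and that each new stereocentre is set by a bought one through a ring constraint, not by open-chain induction.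

Key step: step 12

## Route

Assumptions: (R)-2-methylbutanoic acid 31 is taken as a purchasable reagent. The acetal carbon C2 of 20–24 forms as both epimers, is carried as the mixture, is drawn without configuration and disappears in step 13. The transient centres of 16 and 27 are likewise left undefined.

Step 1
Reactants: 1 (S)-citronellal
Product: 2 (6S)-8,8-dimethoxy-2,6-dimethyloct-2-ene
Conditions: HC(OMe)3, MeOH, PPTS (cat.), rt
Reagents that add atoms: trimethyl orthoformate COC(OC)OC; methanol CO
Why: Acid-catalysed acetalisation with the orthoformate as water scavenger; the weak acid and excess methanol keep the carbonyl-ene cyclisation of citronellal in check, and C3 (the future C2′) is untouched.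

Step 2
Reactants: 2 (6S)-8,8-dimethoxy-2,6-dimethyloct-2-ene
Product: 4 (4S)-6,6-dimethoxy-4-methylhexan-1-ol, via aldehyde 3 (not isolated)
Conditions: O3, CH2Cl2/MeOH, −78 °C (indicator dye); Me2S; then NaBH4, 0 °C
Reagents that add atoms: ozone [O-][O+]=O
Why: Ozonolysis of the only alkene with reductive work-up; the acetal keeps the two chain ends distinct, and stopping at the first excess of ozone avoids acetal oxidation.

Step 3
Reactants: 4 (4S)-6,6-dimethoxy-4-methylhexan-1-ol
Product: 5 tert-butyl{[(4S)-6,6-dimethoxy-4-methylhexyl]oxy}diphenylsilane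
Conditions: TBDPSCl, imidazole, CH2Cl2, rt
Reagents that add atoms: tert-butylchlorodiphenylsilane CC(C)(C)[Si](Cl)(c1ccccc1)c1ccccc1
Why: Standard silylation of a primary alcohol; TBDPS is chosen because it survives organolithium reagents, Lewis and Brønsted acid, CrO3 and the HF treatments that later remove TBS groups.

Step 4
Reactants: 5 tert-butyl{[(4S)-6,6-dimethoxy-4-methylhexyl]oxy}diphenylsilane
Product: 6 2-[(2S)-5-(TBDPSO)-2-methylpentyl]-1,3-dithiane
Conditions: HS(CH2)3SH, BF3·OEt2, CH2Cl2, −20 → 0 °C
Reagents that add atoms: propane-1,3-dithiol SCCCS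
Why: Lewis-acid transthioacetalisation of the dimethyl acetal, which turns the future C4 into an acyl-anion equivalent (Corey–Seebach umpolung).

Step 5
Reactants: 7 2-methyl-1,3-dithiane; 8 (R)-epichlorohydrin
Product: 11 2-methyl-2-{[(2R)-oxiran-2-yl]methyl}-1,3-dithiane, via lithiodithiane 9 (not isolated), via chlorohydrin alkoxide 10 (not isolated)
Conditions: n-BuLi, THF, −30 °C; 8, −78 °C → rt
Reagents that add atoms: none
Why: Corey–Seebach lithiation, attack at the epoxide CH2 of 8 and closure of the chlorohydrin alkoxide on warming. The C–O bond of the stereocentre is never broken, so (R)-8 gives (R)-11, with the former chloromethyl carbon (future C3a) as the new epoxide terminus.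

Step 6
Reactants: 6 2-[(2S)-5-(TBDPSO)-2-methylpentyl]-1,3-dithiane; 11 2-methyl-2-{[(2R)-oxiran-2-yl]methyl}-1,3-dithiane
Product: 14 tert-butyl{[(2R)-1-(2-methyl-1,3-dithian-2-yl)-3-{2-[(2S)-5-(TBDPSO)-2-methylpentyl]-1,3-dithian-2-yl}propan-2-yl]oxy}dimethylsilane, via lithiodithiane 12 (not isolated), via lithium alkoxide 13 (not isolated)
Conditions: t-BuLi, THF/HMPA (10:1), −78 °C; 11, −78 → −20 °C; TBSOTf, −78 → 0 °C
Reagents that add atoms: tert-butyldimethylsilyl trifluoromethanesulfonate CC(C)(C)[Si](C)(C)OS(=O)(=O)C(F)(F)F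
Why: The lithiated 2-alkyl dithiane opens the terminal epoxide at CH2 and forms C3a–C4 (dithiane–epoxide linchpin coupling). The alkoxide is silylated in the same flask, so the C7a oxygen is never a free β-hydroxy ketone oxygen later, and C7a (R) comes unchanged from 8.

Step 7
Reactants: 14 the bis-dithiane TBS ether of step 6
Product: 15 (4R,8S)-4-(TBSO)-11-(TBDPSO)-8-methylundecane-2,6-dione
Conditions: MeI, CaCO3, MeCN/H2O (9:1), 45 °C
Reagents that add atoms: water O
Why: Alkylative hydrolysis of both dithianes (S-methylation, loss of the sulfonium group, capture by water) under CaCO3 buffer, mild enough for the β-silyloxy diketone and both silyl ethers.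

Step 8
Reactants: 15 (4R,8S)-4-(TBSO)-11-(TBDPSO)-8-methylundecane-2,6-dione
Product: 17 (5R)-5-(TBSO)-3-methyl-2-[(2S)-5-(TBDPSO)pentan-2-yl]cyclohex-2-en-1-one, via ketol 16 (not isolated)
Conditions: p-TsOH·H2O (cat.), benzene, 4 Å MS, 60 °C
Reagents that add atoms: none
Why: Acid-catalysed intramolecular aldol condensation (6-enolendo-exo-trig) through the more substituted enol of the C4 ketone onto the methyl ketone, then loss of the tertiary hydroxyl. Acid is preferred to base because a silyl ether oxygen is a poor leaving group under acid while the tertiary carbinol ionises easily, and the tetrasubstituted enone is the thermodynamic regioisomer.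

Step 9
Reactants: 17 (5R)-5-(TBSO)-3-methyl-2-[(2S)-5-(TBDPSO)pentan-2-yl]cyclohex-2-en-1-one
Product: 18 (5R)-5-hydroxy-3-methyl-2-[(2S)-5-(TBDPSO)pentan-2-yl]cyclohex-2-en-1-one
Conditions: HF·pyridine, pyridine/THF, 0 °C → rt
Reagents that add atoms: none
Why: Fluoride cleavage of the secondary TBS ether; a primary TBDPS ether reacts markedly more slowly with HF·pyridine, and the buffered medium leaves the β-hydroxy enone alone.

Step 10
Reactants: 18 (5R)-5-hydroxy-3-methyl-2-[(2S)-5-(TBDPSO)pentan-2-yl]cyclohex-2-en-1-one; 19 ethyl vinyl ether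
Product: 20 (5R)-5-(2-bromo-1-ethoxyethoxy)-3-methyl-2-[(2S)-5-(TBDPSO)pentan-2-yl]cyclohex-2-en-1-one
Conditions: NBS, CH2Cl2, −40 → 0 °C
Reagents that add atoms: N-bromosuccinimide O=C1CCC(=O)N1Br
Why: Bromoalkoxylation of the vinyl ether (Ueno–Stork bromoacetal formation): NBS gives the α-bromo oxocarbenium ion, which the C7a hydroxyl captures under neutral conditions. Both acetal epimers form, which is immaterial.

Step 11
Reactants: 20 (5R)-5-(2-bromo-1-ethoxyethoxy)-3-methyl-2-[(2S)-5-(TBDPSO)pentan-2-yl]cyclohex-2-en-1-one
Product: 22 (6R)-6-(2-bromo-1-ethoxyethoxy)-2-(TBSO)-4-methyl-3-[(2S)-5-(TBDPSO)pentan-2-yl]cyclohexa-1,3-diene, via lithium dienolate 21 (not isolated)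
Conditions: LiN(iPr)2, THF, −78 °C; TBSOTf, −78 °C; Et3N quench
Reagents that add atoms: tert-butyldimethylsilyl trifluoromethanesulfonate CC(C)(C)[Si](C)(C)OS(=O)(=O)C(F)(F)F
Why: Kinetic deprotonation of the enone at the α′-methylene C3a gives the cross-conjugated dienolate, which the silyl triflate O-silylates at once (kinetic silyl dienol ether formation). Low temperature and immediate trapping are meant to outrun loss of the β-acetal oxygen and attack on the bromide.

Step 12
Reactants: 22 (6R)-6-(2-bromo-1-ethoxyethoxy)-2-(TBSO)-4-methyl-3-[(2S)-5-(TBDPSO)pentan-2-yl]cyclohexa-1,3-diene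
Product: 23 (3aR,4R,7aR)-4-(TBSO)-2-ethoxy-6-methyl-5-[(2S)-5-(TBDPSO)pentan-2-yl]-2,3,3a,4,7,7a-hexahydro-1-benzofuran
Conditions: Bu3SnH (slow addition), AIBN (cat.), benzene (0.01 M), 80 °C
Reagents that add atoms: none
Why: Bu3Sn• abstracts bromine from 22 to give a primary radical at C3, which adds to C3a of the 2-silyloxy diene; the closest known reaction type is the Ueno–Stork haloacetal radical cyclisation onto alkenes, enol ethers and dienes. The oxygen ring closes in the 5-exo-trig mode, and the short tether from the C7a oxygen can reach C3a only on the face where that oxygen stands, so C7a controls C3a and the fusion is cis. The adduct is an allyl radical spread over C4 and C6 and stabilised by the silyloxy group. Bu3SnH then transfers hydrogen to C4 from the face opposite the new C3a–C3 bond (the convex face of the bicycle), so C3a controls C4 and the C4 oxygen ends up cis to C3 and O1. Three selectivities are needed: 5-exo over 6-endo attack, secured by the tether length and the fully substituted C4; hydrogen capture at C4 and not C6, favoured because C6 is a tertiary methyl-bearing terminus while C4 is secondary and capture there keeps the tetrasubstituted all-carbon alkene; and the facial selectivity just described. The bulkier donor (Me3Si)3SiH is held in reserve to sharpen the preference for the less hindered terminus.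

Step 13
Reactants: 23 (3aR,4R,7aR)-4-(TBSO)-2-ethoxy-6-methyl-5-[(2S)-5-(TBDPSO)pentan-2-yl]-2,3,3a,4,7,7a-hexahydro-1-benzofuran
Product: 25 (3aR,4R,7aR)-4-(TBSO)-6-methyl-5-[(2S)-5-(TBDPSO)pentan-2-yl]-3a,4,7,7a-tetrahydro-1-benzofuran-2(3H)-one, via lactol 24 (not isolated)
Conditions: CrO3, H2SO4 (aq.), acetone, 0 °C
Reagents that add atoms: water O
Why: Jones oxidation of a lactol ether: the aqueous acid opens the acetal to lactol 24, which CrO3 oxidises to the γ-lactone, erasing the acetal centre. The hindered secondary TBS ether and the primary TBDPS ether are expected to tolerate brief exposure at 0 °C.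

Step 14
Reactants: 25 (3aR,4R,7aR)-4-(TBSO)-6-methyl-5-[(2S)-5-(TBDPSO)pentan-2-yl]-3a,4,7,7a-tetrahydro-1-benzofuran-2(3H)-one
Product: 29 (3aR,4R,7aR)-4-(TBSO)-6-methyl-3-methylidene-5-[(2S)-5-(TBDPSO)pentan-2-yl]-3a,4,7,7a-tetrahydro-1-benzofuran-2(3H)-one, via lithium enolate 26 (not isolated), via Mannich base 27 (not isolated), via methiodide 28 (not isolated)
Conditions: LiN(iPr)2, THF, −78 °C; CH2=NMe2+ I− (Eschenmoser's salt), −78 → 0 °C; MeI, MeOH, rt; NaHCO3 (aq.), CH2Cl2, rt
Reagents that add atoms: N,N-dimethylmethyleneiminium iodide C=[N+](C)C.[I-]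
Why: α-Methylenation by the Mannich route: enolate aminomethylation, quaternisation and base-induced loss of trimethylamine. No leaving group is β to the enolate carbon, C3a is not deprotonated, and the methylene is installed before the base-sensitive ester.

Step 15
Reactants: 29 (3aR,4R,7aR)-4-(TBSO)-6-methyl-3-methylidene-5-[(2S)-5-(TBDPSO)pentan-2-yl]-3a,4,7,7a-tetrahydro-1-benzofuran-2(3H)-one
Product: 30 (3aS,4R,7aR)-4-hydroxy-6-methyl-3-methylidene-5-[(2S)-5-(TBDPSO)pentan-2-yl]-3a,4,7,7a-tetrahydro-1-benzofuran-2(3H)-one
Conditions: HF (48% aq.), MeCN, 0 °C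
Reagents that add atoms: none
Why: Selective desilylation: TBDPS ethers are far more stable to aqueous HF than TBS ethers, which should outweigh the hindrance at C4. The C4–O bond is not broken, so the configuration is kept (the descriptor at C3a changes only through priority).

Step 16
Reactants: 30 (3aS,4R,7aR)-4-hydroxy-6-methyl-3-methylidene-5-[(2S)-5-(TBDPSO)pentan-2-yl]-3a,4,7,7a-tetrahydro-1-benzofuran-2(3H)-one; 31 (R)-2-methylbutanoic acid
Product: 33 (3aR,4R,7aR)-6-methyl-3-methylidene-2-oxo-5-[(2S)-5-(TBDPSO)pentan-2-yl]-2,3,3a,4,7,7a-hexahydro-1-benzofuran-4-yl (2R)-2-methylbutanoate, via O-acylisourea 32 (not isolated)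
Conditions: DCC, DMAP, CH2Cl2, 0 °C → rt
Reagents that add atoms: none
Why: Steglich esterification through the O-acylisourea and the acylpyridinium ion; no base strong enough to epimerise the acid α-centre or to isomerise the methylene lactone is present.

Step 17
Reactants: 33 the TBDPS-protected ester of step 16
Product: 34 (3aR,4R,7aR)-5-[(2S)-5-hydroxypentan-2-yl]-6-methyl-3-methylidene-2-oxo-2,3,3a,4,7,7a-hexahydro-1-benzofuran-4-yl (2R)-2-methylbutanoate
Conditions: HF·pyridine, THF, 0 °C → rt
Reagents that add atoms: none
Why: Fluoride cleavage of the primary TBDPS ether under buffered acidic conditions that leave the ester, the allylic C–O bond and the methylene lactone intact.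

## Compound list

1 | (S)-citronellal, (3S)-3,7-dimethyloct-6-enal | O=CC[C@@H](C)CCC=C(C)C | starting material
2 | (6S)-8,8-dimethoxy-2,6-dimethyloct-2-ene | COC(OC)C[C@@H](C)CCC=C(C)C | intermediate
3 | (4S)-6,6-dimethoxy-4-methylhexanal | COC(OC)C[C@@H](C)CCC=O | intermediate
4 | (4S)-6,6-dimethoxy-4-methylhexan-1-ol | COC(OC)C[C@@H](C)CCCO | intermediate
5 | tert-butyl{[(4S)-6,6-dimethoxy-4-methylhexyl]oxy}diphenylsilane | COC(OC)C[C@@H](C)CCCO[Si](c1ccccc1)(c1ccccc1)C(C)(C)C | intermediate
6 | 2-[(2S)-5-(TBDPSO)-2-methylpentyl]-1,3-dithiane | C1(C[C@@H](C)CCCO[Si](c2ccccc2)(c2ccccc2)C(C)(C)C)SCCCS1 | intermediate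
7 | 2-methyl-1,3-dithiane | CC1SCCCS1 | starting material
8 | (R)-epichlorohydrin, (2R)-2-(chloromethyl)oxirane | ClC[C@H]1CO1 | starting material
9 | 2-lithio-2-methyl-1,3-dithiane | [Li]C1(C)SCCCS1 | intermediate
10 | lithium (2R)-1-chloro-3-(2-methyl-1,3-dithian-2-yl)propan-2-olate | CC1(C[C@@H](O[Li])CCl)SCCCS1 | intermediate
11 | 2-methyl-2-{[(2R)-oxiran-2-yl]methyl}-1,3-dithiane | CC1(C[C@@H]2CO2)SCCCS1 | intermediate
12 | 2-lithio derivative of 6 | [Li]C1(C[C@@H](C)CCCO[Si](c2ccccc2)(c2ccccc2)C(C)(C)C)SCCCS1 | intermediate
13 | lithium (2R)-1-(2-methyl-1,3-dithian-2-yl)-3-{2-[(2S)-5-(TBDPSO)-2-methylpentyl]-1,3-dithian-2-yl}propan-2-olate | CC1(C[C@@H](O[Li])CC2(C[C@@H](C)CCCO[Si](c3ccccc3)(c3ccccc3)C(C)(C)C)SCCCS2)SCCCS1 | intermediate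
14 | TBS ether of the alcohol corresponding to 13, (2R) at the carbinol carbon, (2S) in the side chain | CC1(C[C@@H](O[Si](C)(C)C(C)(C)C)CC2(C[C@@H](C)CCCO[Si](c3ccccc3)(c3ccccc3)C(C)(C)C)SCCCS2)SCCCS1 | intermediate
15 | (4R,8S)-4-(TBSO)-11-(TBDPSO)-8-methylundecane-2,6-dione | CC(=O)C[C@@H](O[Si](C)(C)C(C)(C)C)CC(=O)C[C@@H](C)CCCO[Si](c1ccccc1)(c1ccccc1)C(C)(C)C | intermediate
16 | (5R)-5-(TBSO)-3-hydroxy-3-methyl-2-[(2S)-5-(TBDPSO)pentan-2-yl]cyclohexan-1-one, mixture at C2 and C3 | CC1(O)C[C@@H](O[Si](C)(C)C(C)(C)C)CC(=O)C1[C@@H](C)CCCO[Si](c2ccccc2)(c2ccccc2)C(C)(C)C | intermediate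
17 | (5R)-5-(TBSO)-3-methyl-2-[(2S)-5-(TBDPSO)pentan-2-yl]cyclohex-2-en-1-one | CC(C)(C)[Si](C)(C)O[C@@H]1CC(C)=C([C@@H](C)CCCO[Si](c2ccccc2)(c2ccccc2)C(C)(C)C)C(=O)C1 | intermediate
18 | (5R)-5-hydroxy-3-methyl-2-[(2S)-5-(TBDPSO)pentan-2-yl]cyclohex-2-en-1-one | O[C@@H]1CC(C)=C([C@@H](C)CCCO[Si](c2ccccc2)(c2ccccc2)C(C)(C)C)C(=O)C1 | intermediate
19 | ethyl vinyl ether | C=COCC | starting material
20 | (5R)-5-(2-bromo-1-ethoxyethoxy)-3-methyl-2-[(2S)-5-(TBDPSO)pentan-2-yl]cyclohex-2-en-1-one, both acetal epimers | BrCC(OCC)O[C@@H]1CC(C)=C([C@@H](C)CCCO[Si](c2ccccc2)(c2ccccc2)C(C)(C)C)C(=O)C1 | intermediate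
21 | lithium cross-conjugated dienolate of 20 (O-lithiated at C4, C3a=C4 and C5=C6) | BrCC(OCC)O[C@@H]1CC(C)=C([C@@H](C)CCCO[Si](c2ccccc2)(c2ccccc2)C(C)(C)C)C(O[Li])=C1 | intermediate
22 | (6R)-6-(2-bromo-1-ethoxyethoxy)-2-(TBSO)-4-methyl-3-[(2S)-5-(TBDPSO)pentan-2-yl]cyclohexa-1,3-diene, both acetal epimers | BrCC(OCC)O[C@@H]1CC(C)=C([C@@H](C)CCCO[Si](c2ccccc2)(c2ccccc2)C(C)(C)C)C(O[Si](C)(C)C(C)(C)C)=C1 | intermediate
23 | (3aR,4R,7aR)-4-(TBSO)-2-ethoxy-6-methyl-5-[(2S)-5-(TBDPSO)pentan-2-yl]-2,3,3a,4,7,7a-hexahydro-1-benzofuran, both C2 epimers | C1C(OCC)O[C@@H]2CC(C)=C([C@@H](C)CCCO[Si](c3ccccc3)(c3ccccc3)C(C)(C)C)[C@H](O[Si](C)(C)C(C)(C)C)[C@H]12 | intermediate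
24 | (3aR,4R,7aR)-4-(TBSO)-6-methyl-5-[(2S)-5-(TBDPSO)pentan-2-yl]-2,3,3a,4,7,7a-hexahydro-1-benzofuran-2-ol, both C2 epimers | C1C(O)O[C@@H]2CC(C)=C([C@@H](C)CCCO[Si](c3ccccc3)(c3ccccc3)C(C)(C)C)[C@H](O[Si](C)(C)C(C)(C)C)[C@H]12 | intermediate
25 | (3aR,4R,7aR)-4-(TBSO)-6-methyl-5-[(2S)-5-(TBDPSO)pentan-2-yl]-3a,4,7,7a-tetrahydro-1-benzofuran-2(3H)-one | C1C(=O)O[C@@H]2CC(C)=C([C@@H](C)CCCO[Si](c3ccccc3)(c3ccccc3)C(C)(C)C)[C@H](O[Si](C)(C)C(C)(C)C)[C@H]12 | intermediate
26 | lithium enolate of 25 (C3=C2–OLi) | C1=C(O[Li])O[C@@H]2CC(C)=C([C@@H](C)CCCO[Si](c3ccccc3)(c3ccccc3)C(C)(C)C)[C@H](O[Si](C)(C)C(C)(C)C)[C@H]12 | intermediate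
27 | 3-[(dimethylamino)methyl] derivative of 25, (3aR,4R,7aR), C3 undefined | CN(C)CC1C(=O)O[C@@H]2CC(C)=C([C@@H](C)CCCO[Si](c3ccccc3)(c3ccccc3)C(C)(C)C)[C@H](O[Si](C)(C)C(C)(C)C)[C@H]12 | intermediate
28 | trimethylammonium iodide (methiodide) of 27 | C[N+](C)(C)CC1C(=O)O[C@@H]2CC(C)=C([C@@H](C)CCCO[Si](c3ccccc3)(c3ccccc3)C(C)(C)C)[C@H](O[Si](C)(C)C(C)(C)C)[C@H]12.[I-] | intermediate
29 | (3aR,4R,7aR)-4-(TBSO)-6-methyl-3-methylidene-5-[(2S)-5-(TBDPSO)pentan-2-yl]-3a,4,7,7a-tetrahydro-1-benzofuran-2(3H)-one | C=C1C(=O)O[C@@H]2CC(C)=C([C@@H](C)CCCO[Si](c3ccccc3)(c3ccccc3)C(C)(C)C)[C@H](O[Si](C)(C)C(C)(C)C)[C@H]12 | intermediate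
30 | (3aS,4R,7aR)-4-hydroxy-6-methyl-3-methylidene-5-[(2S)-5-(TBDPSO)pentan-2-yl]-3a,4,7,7a-tetrahydro-1-benzofuran-2(3H)-one | C=C1C(=O)O[C@@H]2CC(C)=C([C@@H](C)CCCO[Si](c3ccccc3)(c3ccccc3)C(C)(C)C)[C@H](O)[C@H]12 | intermediate
31 | (R)-2-methylbutanoic acid | CC[C@@H](C)C(=O)O | starting material
32 | O-[(2R)-2-methylbutanoyl]-N,N′-dicyclohexylisourea | CC[C@@H](C)C(=O)OC(=NC1CCCCC1)NC1CCCCC1 | intermediate
33 | (3aR,4R,7aR)-6-methyl-3-methylidene-2-oxo-5-[(2S)-5-(TBDPSO)pentan-2-yl]-2,3,3a,4,7,7a-hexahydro-1-benzofuran-4-yl (2R)-2-methylbutanoate | C=C1C(=O)O[C@@H]2CC(C)=C([C@@H](C)CCCO[Si](c3ccccc3)(c3ccccc3)C(C)(C)C)[C@H](OC(=O)[C@H](C)CC)[C@H]12 | intermediate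
34 | (3aR,4R,7aR)-5-[(2S)-5-hydroxypentan-2-yl]-6-methyl-3-methylidene-2-oxo-2,3,3a,4,7,7a-hexahydro-1-benzofuran-4-yl (2R)-2-methylbutanoate | C=C1C(=O)O[C@@H]2CC(C)=C([C@@H](C)CCCO)[C@H](OC(=O)[C@H](C)CC)[C@H]12 | target

## Step count and least certain steps

Total: 17 steps. Longest linear sequence: 16 steps (steps 1–4 and 6–17); step 5 is the side branch.

**Step 12 (key step).** The most likely failure is hydrogen transfer to the other allyl terminus, C6, which would give the silyl enol ether isomer and lose the tetrasubstituted alkene. Incomplete facial selectivity at C4 is the second risk. Both arise because the allyl radical is long-lived enough to choose. The fallback is an ionic closure that sets out from 20 and returns at 23: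
- The lithium dienolate 21 is generated as in step 11 but not silylated; on addition of DMPU and warming it is alkylated at C3a by the tethered bromide (5-exo-tet), giving the cis-fused keto lactol ether F1.
- Reduction with NaBH4 and CeCl3·7H2O from the convex face gives the allylic alcohol F2 with the C4 oxygen cis to C3.
- Silylation with TBSOTf and 2,6-lutidine gives 23.

**Step 8.** Acid may cause loss of the C7a silyloxy group followed by aromatisation to a phenol, hydrolysis of the TBS ether by the water released, or closure through the methyl group, because the desired dehydration and these pathways run under the same catalyst. The fallback separates the two events and sets out from 15, returning at 17. Aldol addition with catalytic KOC(CH3)3 in THF at low temperature gives the ketol 16, which is isolated. Its tertiary hydroxyl is converted with (CF3CO)2O, Et3N and DMAP into the trifluoroacetate F3, which loses trifluoroacetate under the amine at room temperature, conditions too mild to expel a silyloxy group.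

**Step 11.** The lithium dienolate may fragment by expelling the β-acetal oxygen, or may attack the bromide, before silylation. γ-Deprotonation would give the extended isomer. The fallback avoids a free enolate altogether and leads from 20 to 22 with no compound outside the list (F0). Soft enolisation with TBSOTf and Et3N in CH2Cl2 at −78 °C removes the C3a proton from the O-silylated oxocarbenium ion, so no species able to eliminate or alkylate is formed.

**Step 13.** The aqueous acid of the chromium reagent may strip the allylic C4 silyl ether, after which the freed alcohol is oxidised to the enone. The fallback sets out from 23 and returns at 25 with no compound outside the list (F0). Hydrolysis with PPTS in aqueous acetone gives the lactol 24, which is isolated and oxidised under neutral conditions with Ag2CO3 on Celite in hot benzene, a reagent selective for lactols.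

**Step 15.** Desilylation may be unselective, with the primary TBDPS ether lost along with the hindered C4 TBS ether, or C4 may not react at all. The fallback gives up selectivity at this point and restores it by sterics; it sets out from 29 and returns at 30. Excess HF·pyridine removes both silyl groups to give the diol F4, and TBDPSCl with imidazole at 0 °C silylates only the primary hydroxyl, regenerating 30.

## Further compounds

F1 | step 12 | (3aR,7aR)-2-ethoxy-6-methyl-5-[(2S)-5-(TBDPSO)pentan-2-yl]-3,3a,7,7a-tetrahydro-1-benzofuran-4(2H)-one, both C2 epimers | C1C(OCC)O[C@@H]2CC(C)=C([C@@H](C)CCCO[Si](c3ccccc3)(c3ccccc3)C(C)(C)C)C(=O)[C@H]12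
F2 | step 12 | (3aS,4R,7aR)-2-ethoxy-6-methyl-5-[(2S)-5-(TBDPSO)pentan-2-yl]-2,3,3a,4,7,7a-hexahydro-1-benzofuran-4-ol, both C2 epimers | C1C(OCC)O[C@@H]2CC(C)=C([C@@H](C)CCCO[Si](c3ccccc3)(c3ccccc3)C(C)(C)C)[C@H](O)[C@H]12
F3 | step 8 | trifluoroacetate of ketol 16 at the tertiary hydroxyl | CC1(OC(=O)C(F)(F)F)C[C@@H](O[Si](C)(C)C(C)(C)C)CC(=O)C1[C@@H](C)CCCO[Si](c2ccccc2)(c2ccccc2)C(C)(C)C
F0 | step 11 | none | none
F0 | step 13 | none | none
F4 | step 15 | (3aS,4R,7aR)-4-hydroxy-5-[(2S)-5-hydroxypentan-2-yl]-6-methyl-3-methylidene-3a,4,7,7a-tetrahydro-1-benzofuran-2(3H)-one | C=C1C(=O)O[C@@H]2CC(C)=C([C@@H](C)CCCO)[C@H](O)[C@H]12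
A1 | alternative 1 | (4R,6S)-4-(TBSO)-6-methyl-6-{(1E,3S)-6-[(4-methoxybenzyl)oxy]-3-methyl-1-[(triisopropylsilyl)oxy]hex-1-en-2-yl}oxan-2-one | O=C1C[C@H](O[Si](C)(C)C(C)(C)C)C[C@](C)(O1)/C([C@@H](C)CCCOCc2ccc(OC)cc2)=C/O[Si](C(C)C)(C(C)C)C(C)C
A2 | alternative 1 | (1R,2R,6R)-6-(TBSO)-3-{(2S)-5-[(4-methoxybenzyl)oxy]pentan-2-yl}-4-methyl-2-[(triisopropylsilyl)oxy]cyclohex-3-ene-1-carboxylic acid | CC(C)(C)[Si](C)(C)O[C@@H]1CC(C)=C([C@@H](C)CCCOCc2ccc(OC)cc2)[C@H](O[Si](C(C)C)(C(C)C)C(C)C)[C@@H]1C(=O)O
A3 | alternative 2 | (1R,5R)-2-oxabicyclo[3.2.0]heptane-3,6-dione | C1C(=O)O[C@@H]2CC(=O)[C@H]12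
A4 | alternative 2 | tert-butyl{[(4S)-4-methylhept-5-yn-1-yl]oxy}diphenylsilane | CC#C[C@@H](C)CCCO[Si](c1ccccc1)(c1ccccc1)C(C)(C)C
A5 | alternative 2 | (3aR,7aR)-6-methyl-5-[(2S)-5-(TBDPSO)pentan-2-yl]-3,3a,7,7a-tetrahydro-1-benzofuran-2,4-dione | C1C(=O)O[C@@H]2CC(C)=C([C@@H](C)CCCO[Si](c3ccccc3)(c3ccccc3)C(C)(C)C)C(=O)[C@H]12
A6 | alternative 3 | (3Z,5R)-5-(TBSO)-3-methyl-4-[(2S)-5-(TBDPSO)pentan-2-yl]octa-3,6,7-trienal | O=CC/C(C)=C(/[C@@H](C)CCCO[Si](c1ccccc1)(c1ccccc1)C(C)(C)C)[C@H](O[Si](C)(C)C(C)(C)C)C=C=C
A7 | alternative 3 | (3aR,4R,7aR)-4-(TBSO)-6-methyl-3-methylidene-5-[(2S)-5-(TBDPSO)pentan-2-yl]-3a,4,7,7a-tetrahydro-1-benzofuran-2(3H)-one (identical with 29) | C=C1C(=O)O[C@@H]2CC(C)=C([C@@H](C)CCCO[Si](c3ccccc3)(c3ccccc3)C(C)(C)C)[C@H](O[Si](C)(C)C(C)(C)C)[C@H]12
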